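all flasks: G 0.96 mM (held)

| run | Z | remark | time |
|---|---|---|---|
| epsilon | 30 mM | run made earlier |  |
| flask | 20 mM |  | 10 h |

epsilon run (percent of the Z charged)

| time / min | D / % | Z / % |
|---|---|---|
| 3.00 | 0.9 | 97.0 |
| 10.0 | 3.1 | 90.1 |
| 15.0 | 6.7 | 83.7 |
| 25.0 | 11.0 | 75.5 |
| 40.0 | 15.6 | 63.0 |
| 50.0 | 17.3 | 55.8 |
| 60.0 | 19.6 | 48.5 |

(each reading ± 1 percentage point)

- at the start none of G is in solution
- L is what G becomes in solution

1. the D standing at 10 h, as a percentage of the Z charged
2. concentration of L in solution at 1.0 h, in percent of saturation
3. the change that raises the amount of D at 10 h, in percent of the Z charged most ("none" if none brings more than 2 percentage points) (Thursday's / Wednesday's / none)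
4. amount of D at 10 h, in percent of the Z charged, after Wednesday's

- Thursday's: doubling the transfer coefficient of G, all else as stated
- Wednesday's: doubling the saturation concentration of G, all else as stated

1. Of the Z charged to the epsilon run, 48.5% stood at 60.0 min and 19.6% was D. The D share (the selectivity), D standing over Z lost, reads 38.1%, with a scatter of 1 percentage point on each reading.

2. The next flask needs a figure for D at 10 h before a change is chosen. In the epsilon run Z fell to half of its charge in 60.0 min, and 10 h is ten times as long. If Z keeps that pace, 0.0720% of the flask's charge remains.

3. The reckoning here takes D as the D share of Z lost, which gives 38.0% for the flask. The forecast is higher, at 41%.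

4. At 3.00 min in the epsilon run, far shorter than 60.0 min, the D share puts D at 1.14%, and the reading is 0.9%, a gap smaller than the scatter of 1 point. So these readings show no delay in D, and the next run goes to Wednesday's, which raises the level L can reach, rather than Thursday's, which speeds its arrival.

5. The forecast gives L at 85% of saturation at 1.0 h, Wednesday's as the best change, and 57% of D at 10 h after it, holding that “Gas supply is therefore not badly limiting.”

    Z + L ⇌ D (K = 7600 /M, k = 410 /M/h)
    2 L → Q (k = 87.4 /M/h)
    Z + D → E (k = 6.53 /M/h)
    G ⇌ L, rate k4*(csat - [L]) (kL = 46.5 /h)
    Z → J (k = 0.382 /h)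

The flask gives 32.2% of D at 10 h, and L at 92.3% of saturation at 1.0 h. Wednesday's reaches 47.4%, a gain of 15 points against 0.71 points for Thursday's. On the Z lost so far, the D share gives 36.9% for the same flask stopped at 6.0 h, which holds 36.1% of D, but 37.2% at 10 h, above the 32.2% found. The step between Z + L and D has a relaxation half-life of 1.10 h at 10.0 h, short against 10 h, and at that time Z passes into J at 0.97 times the forward rate of Z + L into D. Left to 100 h, the flask holds 2.77% of D and 85.2% of J.

(The earlier runs and the new flask stem from a simulated flask with constants of no real substance; scatter was added.)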